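**Strategy**

The target is an all-trans chalcone–diene Diels–Alder adduct that carries a (2R,3R)-dihydroflavonol. Everything rests on opening the pyranone ring C between the aryl ketone carbon C4 and the carbinol carbon C3: this α-ketol is read as an oxidised pinacol. A SmI2 ketyl cyclisation of a dialdehyde (aryl CHO tethered through the O1–C2 aryl ether to an α-aryloxy aldehyde) closes ring C, forms C3–C4 and relays the one catalytically set centre, C2, to C3 and C4 in a single event; benzylic oxidation then gives the ketol. The bromo-flavanonol is extended to a diene and joined to a 2′-hydroxychalcone by a chiral borate-catalysed Diels–Alder reaction.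

Key step: step 6

Remark: the ligand enantiomer written in step 2 is that expected to give the drawn configuration; the antipodal ligand is used if the sense of induction proves to be the other one. In step 14 the ligand enantiomer is the one that gives the configuration drawn.
Remark: salts, metal alkoxides and catalyst-bound forms of numbered compounds are not numbered separately.

**Route**

Step 1
Reactants: 1 5-bromo-2-hydroxybenzaldehyde
Product: 2 5-bromo-2-(methoxymethoxy)benzaldehyde
Conditions: MOMCl, i-Pr2NEt, CH2Cl2, 0 °C → rt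
Reagents that add atoms: chloromethyl methyl ether (MOMCl), COCCl
Why: O-alkylation of the phenol with an α-chloro ether (Williamson-type etherification) should be clean under amine base and masks the acidic hydroxyl for the organometallic and reductive steps; no stereocentre is involved.

Step 2
Reactants: 2 5-bromo-2-(methoxymethoxy)benzaldehyde
Product: 3 (1S)-1-[5-bromo-2-(methoxymethoxy)phenyl]prop-2-en-1-ol
Conditions: (CH2=CH)2Zn (from CH2=CHMgBr and ZnCl2), (−)-DAIB (5 mol %), Et2O/toluene, 0 °C; aq NH4Cl
Reagents that add atoms: divinylzinc, C=C[Zn]C=C (made in the flask from vinylmagnesium bromide, C=C[Mg]Br, and ZnCl2)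
Why: amino-alcohol-catalysed enantioselective 1,2-addition of an alkenylzinc to an aryl aldehyde should set the carbinol centre (the later C2 of the flavanonol) as S by ligand-controlled attack on one aldehyde face, the aryl bromide and the MOM ether being inert to the organozinc.

Step 3
Reactants: 4 2-fluoro-4-hydroxybenzaldehyde
Product: 5 2-fluoro-4-(methoxymethoxy)benzaldehyde
Conditions: MOMCl, i-Pr2NEt, CH2Cl2, 0 °C → rt
Reagents that add atoms: chloromethyl methyl ether (MOMCl), COCCl
Why: O-alkylation of the phenol (Williamson-type etherification) removes the acidic proton that would otherwise quench the alkoxide and deactivate the ring in step 4.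

Step 4
Reactants: 3 (1S)-1-[5-bromo-2-(methoxymethoxy)phenyl]prop-2-en-1-ol; 5 2-fluoro-4-(methoxymethoxy)benzaldehyde
Product: 6 2-{[(1S)-1-[5-bromo-2-(methoxymethoxy)phenyl]prop-2-en-1-yl]oxy}-4-(methoxymethoxy)benzaldehyde
Conditions: NaH, DMF, 0 °C → rt
Reagents that add atoms: none
Why: nucleophilic aromatic substitution, in which the sodium alkoxide of 3 should displace the fluoride activated by the ortho-formyl group through a Meisenheimer adduct; the C–O bond of the stereocentre is not touched, so its configuration is retained, and the unactivated aryl bromide does not react.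

Step 5
Reactants: 6 2-{[(1S)-1-[5-bromo-2-(methoxymethoxy)phenyl]prop-2-en-1-yl]oxy}-4-(methoxymethoxy)benzaldehyde
Product: 8 2-{[(1R)-1-[5-bromo-2-(methoxymethoxy)phenyl]-2-oxoethyl]oxy}-4-(methoxymethoxy)benzaldehyde, via secondary ozonide 7 (not isolated)
Conditions: O3, CH2Cl2, −78 °C (Sudan III end point); PPh3, −78 °C → rt; crude product used at once
Reagents that add atoms: ozone, [O-][O+]=O
Why: ozonolysis with reductive work-up should cleave only the isolated terminal alkene (the donor-substituted arenes react far more slowly at −78 °C under indicator control) and leaves the stereocentre untouched (S becomes R by priority change only); the enolisable aldehyde 8 is therefore carried on cold and without chromatography.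

Step 6
Reactants: 8 2-{[(1R)-1-[5-bromo-2-(methoxymethoxy)phenyl]-2-oxoethyl]oxy}-4-(methoxymethoxy)benzaldehyde
Product: 9 (2R,3S,4S)-2-[5-bromo-2-(methoxymethoxy)phenyl]-7-(methoxymethoxy)-3,4-dihydro-2H-chromene-3,4-diol
Conditions: SmI2 (2.5 equiv), t-BuOH, THF (0.01 M, slow addition of 8), −78 °C → −20 °C
Reagents that add atoms: none
Why: SmI2 should reduce the conjugated aryl aldehyde selectively to a samarium ketyl, which adds to the Sm(III)-activated aliphatic formyl carbon and, after a second electron transfer and protonation, gives the cyclic cis-diol; the closest known reaction type is the SmI2-mediated intramolecular pinacol coupling of 1,6-dialdehydes. The dihydropyran ring is closed by a 6-exo-trig attack of the ketyl carbon (future C4) on the formyl carbon (future C3). C3 is controlled by the existing C2 centre: in the chair-like transition state the C2 aryl group sits pseudo-equatorial and the bulky samarium-bound oxygen at C3 turns away from it, so the C3 oxygen ends trans to the aryl group (3S). C4 is controlled by Sm(III) bridging of the two oxygens, which places the C4 oxygen cis to that at C3 (4S); this centre is erased in step 7. The step needs ketyl formation at the aryl aldehyde and not at the α-aryloxy aldehyde (whose ketyl would expel the aryloxide), which the lower reduction potential of the aryl aldehyde secures, and cyclisation over dimerisation, which the six-membered tether and high dilution secure. The cold, non-basic conditions should preserve the enolisable C2 centre, and aryl bromide and MOM ethers are inert to SmI2 in THF without HMPA.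

Step 7
Reactants: 9 (2R,3S,4S)-2-[5-bromo-2-(methoxymethoxy)phenyl]-7-(methoxymethoxy)-3,4-dihydro-2H-chromene-3,4-diol
Product: 10 (2R,3R)-2-[5-bromo-2-(methoxymethoxy)phenyl]-3-hydroxy-7-(methoxymethoxy)-2,3-dihydro-4H-chromen-4-one
Conditions: DDQ (1.1 equiv), CH2Cl2, 0 °C → rt
Reagents that add atoms: none
Why: DDQ oxidation of a benzylic alcohol by hydride abstraction should take only the C4 carbinol, whose C–H is activated by the ortho and para oxygen donors of ring A, while the non-benzylic C3 carbinol and the C2–H on the bromoaryl ring are much less hydridic; C2 and C3 are untouched, so the trans ketol results (3S becomes 3R by priority change only).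

Step 8
Reactants: 10 (2R,3R)-2-[5-bromo-2-(methoxymethoxy)phenyl]-3-hydroxy-7-(methoxymethoxy)-2,3-dihydro-4H-chromen-4-one
Product: 11 (2R,3R)-2-[5-bromo-2-(methoxymethoxy)phenyl]-7-(methoxymethoxy)-3-[(triethylsilyl)oxy]-2,3-dihydro-4H-chromen-4-one
Conditions: TESCl, imidazole, DMF, 0 °C → rt
Reagents that add atoms: chlorotriethylsilane (TESCl), CC[Si](Cl)(CC)CC
Why: silylation of the secondary alcohol under imidazole catalysis should be too mild to enolise C3, and the silyl ether keeps the α-ketol from binding boron in step 14.

Step 9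
Reactants: 12 2-methylbut-1-en-3-yne
Product: 13 tributyl[(1E)-3-methylbuta-1,3-dien-1-yl]stannane
Conditions: Bu3SnH, AIBN (cat.), neat, sealed tube, 80 °C
Reagents that add atoms: tributyltin hydride, CCCC[SnH](CCCC)CCCC
Why: radical hydrostannation of the terminal alkyne should place tin on the terminal carbon and, through reversible stannyl radical addition, converge on the E-dienylstannane.

Step 10
Reactants: 11 (2R,3R)-2-[5-bromo-2-(methoxymethoxy)phenyl]-7-(methoxymethoxy)-3-[(triethylsilyl)oxy]-2,3-dihydro-4H-chromen-4-one; 13 tributyl[(1E)-3-methylbuta-1,3-dien-1-yl]stannane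
Product: 14 (2R,3R)-7-(methoxymethoxy)-2-{2-(methoxymethoxy)-5-[(1E)-3-methylbuta-1,3-dien-1-yl]phenyl}-3-[(triethylsilyl)oxy]-2,3-dihydro-4H-chromen-4-one
Conditions: Pd(PPh3)4 (5 mol %), BHT (cat.), toluene, 100 °C
Reagents that add atoms: none
Why: Stille coupling (oxidative addition into the C–Br bond, transmetalation, reductive elimination) should transfer the dienyl group with retention of the E geometry under neutral conditions that spare the base-sensitive flavanone, the silyl ether and both stereocentres.

Step 11
Reactants: 15 2,4-dihydroxybenzaldehyde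
Product: 16 2,4-bis(methoxymethoxy)benzaldehyde
Conditions: MOMCl (3 equiv), i-Pr2NEt, CH2Cl2, 0 → 40 °C
Reagents that add atoms: chloromethyl methyl ether (MOMCl), COCCl
Why: double O-alkylation of both phenols (Williamson-type etherification); masking the 2-hydroxyl prevents flavylium or flavanone formation during and after the condensation.

Step 12
Reactants: 17 1-(2,4-dihydroxyphenyl)ethan-1-one
Product: 18 1-[2-hydroxy-4-(methoxymethoxy)phenyl]ethan-1-one
Conditions: MOMCl (1.05 equiv), i-Pr2NEt, CH2Cl2, 0 °C
Reagents that add atoms: chloromethyl methyl ether (MOMCl), COCCl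
Why: the 4-hydroxyl should be alkylated selectively because the 2-hydroxyl is hydrogen-bonded to the ketone and far less nucleophilic; the free 2-OH is the boron-binding handle needed in step 14.

Step 13
Reactants: 16 2,4-bis(methoxymethoxy)benzaldehyde; 18 1-[2-hydroxy-4-(methoxymethoxy)phenyl]ethan-1-one
Product: 19 (2E)-3-[2,4-bis(methoxymethoxy)phenyl]-1-[2-hydroxy-4-(methoxymethoxy)phenyl]prop-2-en-1-one
Conditions: KOH, EtOH/H2O, rt; dilute HCl to pH 5
Reagents that add atoms: none
Why: Claisen–Schmidt condensation (aldol addition, then E1cB dehydration) should give the thermodynamically favoured E-enone, the MOM ethers being stable to hydroxide.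

Step 14
Reactants: 14 (2R,3R)-7-(methoxymethoxy)-2-{2-(methoxymethoxy)-5-[(1E)-3-methylbuta-1,3-dien-1-yl]phenyl}-3-[(triethylsilyl)oxy]-2,3-dihydro-4H-chromen-4-one; 19 (2E)-3-[2,4-bis(methoxymethoxy)phenyl]-1-[2-hydroxy-4-(methoxymethoxy)phenyl]prop-2-en-1-one
Product: 20 [(1R,2R,6S)-6-[2,4-bis(methoxymethoxy)phenyl]-2-{4-(methoxymethoxy)-3-[(2R,3R)-7-(methoxymethoxy)-4-oxo-3-[(triethylsilyl)oxy]-3,4-dihydro-2H-chromen-2-yl]phenyl}-4-methylcyclohex-3-en-1-yl][2-hydroxy-4-(methoxymethoxy)phenyl]methanone
Conditions: B(OPh)3 (20 mol %), VANOL (20 mol %, of the required handedness), 5 Å MS, toluene, rt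
Reagents that add atoms: none
Why: Diels–Alder reaction of a 2′-hydroxychalcone activated as a chelate on a chiral borate, in which the electron-rich 1-aryl-3-methyl diene should add with the usual ortho/para regiochemistry, the E-enone fixes C1/C6 trans, the exo placement of the aroyl group gives C1/C2 trans, and the VANOL ligand shields one enone face to set the absolute configuration (1R,2R,6S), the distant flavanonol centres being unaffected.

Step 15
Reactants: 20 the protected Diels–Alder adduct of step 14
Product: 21 (2R,3R)-2-{5-[(1R,5S,6R)-6-(2,4-dihydroxybenzoyl)-5-(2,4-dihydroxyphenyl)-3-methylcyclohex-2-en-1-yl]-2-hydroxyphenyl}-3,7-dihydroxy-2,3-dihydro-4H-chromen-4-one (CNP0219853.1)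
Conditions: HCl (1.25 M in MeOH), THF, rt → 35 °C, argon
Reagents that add atoms: none
Why: acid-catalysed methanolysis (acetal exchange of the five MOM ethers, solvolysis of the silyl ether) should free all seven hydroxyls under conditions too mild to protonate the trisubstituted alkene, and both the all-trans ketone and the trans-flavanonol are already the thermodynamic isomers.

**Compound list**

1 | 5-bromo-2-hydroxybenzaldehyde | O=Cc1cc(Br)ccc1O | starting material
2 | 5-bromo-2-(methoxymethoxy)benzaldehyde | COCOc1ccc(Br)cc1C=O | intermediate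
3 | (1S)-1-[5-bromo-2-(methoxymethoxy)phenyl]prop-2-en-1-ol | C=C[C@H](O)c1cc(Br)ccc1OCOC | intermediate
4 | 2-fluoro-4-hydroxybenzaldehyde | O=Cc1ccc(O)cc1F | starting material
5 | 2-fluoro-4-(methoxymethoxy)benzaldehyde | COCOc1ccc(C=O)c(F)c1 | intermediate
6 | 2-{[(1S)-1-[5-bromo-2-(methoxymethoxy)phenyl]prop-2-en-1-yl]oxy}-4-(methoxymethoxy)benzaldehyde | C=C[C@H](Oc1cc(OCOC)ccc1C=O)c1cc(Br)ccc1OCOC | intermediate
7 | secondary ozonide of 6: 2-{(R)-[5-bromo-2-(methoxymethoxy)phenyl](1,2,4-trioxolan-3-yl)methoxy}-4-(methoxymethoxy)benzaldehyde, both epimers at the trioxolane carbon, formed and consumed in the flask | O1COOC1[C@H](Oc1cc(OCOC)ccc1C=O)c1cc(Br)ccc1OCOC | intermediate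
8 | 2-{[(1R)-1-[5-bromo-2-(methoxymethoxy)phenyl]-2-oxoethyl]oxy}-4-(methoxymethoxy)benzaldehyde | O=C[C@H](Oc1cc(OCOC)ccc1C=O)c1cc(Br)ccc1OCOC | intermediate
9 | (2R,3S,4S)-2-[5-bromo-2-(methoxymethoxy)phenyl]-7-(methoxymethoxy)-3,4-dihydro-2H-chromene-3,4-diol (2,3-trans, 3,4-cis) | O[C@@H]1[C@H](O)[C@@H](c3cc(Br)ccc3OCOC)Oc2cc(OCOC)ccc21 | intermediate
10 | (2R,3R)-2-[5-bromo-2-(methoxymethoxy)phenyl]-3-hydroxy-7-(methoxymethoxy)-2,3-dihydro-4H-chromen-4-one (trans) | COCOc1ccc(Br)cc1[C@H]2Oc3cc(OCOC)ccc3C(=O)[C@@H]2O | intermediate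
11 | (2R,3R)-2-[5-bromo-2-(methoxymethoxy)phenyl]-7-(methoxymethoxy)-3-[(triethylsilyl)oxy]-2,3-dihydro-4H-chromen-4-one | COCOc1ccc(Br)cc1[C@H]2Oc3cc(OCOC)ccc3C(=O)[C@@H]2O[Si](CC)(CC)CC | intermediate
12 | 2-methylbut-1-en-3-yne | C=C(C)C#C | starting material
13 | tributyl[(1E)-3-methylbuta-1,3-dien-1-yl]stannane | CCCC[Sn](CCCC)(CCCC)/C=C/C(C)=C | intermediate
14 | (2R,3R)-7-(methoxymethoxy)-2-{2-(methoxymethoxy)-5-[(1E)-3-methylbuta-1,3-dien-1-yl]phenyl}-3-[(triethylsilyl)oxy]-2,3-dihydro-4H-chromen-4-one | COCOc1ccc(/C=C/C(C)=C)cc1[C@H]2Oc3cc(OCOC)ccc3C(=O)[C@@H]2O[Si](CC)(CC)CC | intermediate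
15 | 2,4-dihydroxybenzaldehyde | O=Cc1ccc(O)cc1O | starting material
16 | 2,4-bis(methoxymethoxy)benzaldehyde | COCOc1ccc(C=O)c(OCOC)c1 | intermediate
17 | 1-(2,4-dihydroxyphenyl)ethan-1-one | CC(=O)c1ccc(O)cc1O | starting material
18 | 1-[2-hydroxy-4-(methoxymethoxy)phenyl]ethan-1-one | CC(=O)c1ccc(OCOC)cc1O | intermediate
19 | (2E)-3-[2,4-bis(methoxymethoxy)phenyl]-1-[2-hydroxy-4-(methoxymethoxy)phenyl]prop-2-en-1-one | COCOc1ccc(C(=O)/C=C/c2ccc(OCOC)cc2OCOC)c(O)c1 | intermediate
20 | [(1R,2R,6S)-6-[2,4-bis(methoxymethoxy)phenyl]-2-{4-(methoxymethoxy)-3-[(2R,3R)-7-(methoxymethoxy)-4-oxo-3-[(triethylsilyl)oxy]-3,4-dihydro-2H-chromen-2-yl]phenyl}-4-methylcyclohex-3-en-1-yl][2-hydroxy-4-(methoxymethoxy)phenyl]methanone (all-trans cyclohexene) | CC1=C[C@@H](c2ccc(OCOC)c([C@H]3Oc4cc(OCOC)ccc4C(=O)[C@@H]3O[Si](CC)(CC)CC)c2)[C@H](C(=O)c2ccc(OCOC)cc2O)[C@@H](c2ccc(OCOC)cc2OCOC)C1 | intermediate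
21 | (2R,3R)-2-{5-[(1R,5S,6R)-6-(2,4-dihydroxybenzoyl)-5-(2,4-dihydroxyphenyl)-3-methylcyclohex-2-en-1-yl]-2-hydroxyphenyl}-3,7-dihydroxy-2,3-dihydro-4H-chromen-4-one (CNP0219853.1) | CC1=C[C@@H](c2ccc(O)c([C@H]3Oc4cc(O)ccc4C(=O)[C@@H]3O)c2)[C@H](C(=O)c2ccc(O)cc2O)[C@@H](c2ccc(O)cc2O)C1 | target

**Step count and risks**

Total step count: 15. Longest linear sequence: 10 steps (1, 2, 4, 5, 6, 7, 8, 10, 14, 15).

Step 6 (key step). The enolisable α-aryloxy aldehyde may lose its configuration between ozonolysis and cyclisation. Electron transfer to the aliphatic aldehyde may compete and expel the aryloxide. Simple reduction may outrun ring closure, and the facial selectivity at C3 may be poor. The fallback never passes through the aldehyde and forms the same C3–C4 bond by metathesis. It sets out from 6: Wittig methylenation of the aryl aldehyde (Ph3P=CH2 from Ph3PCH3Br and KOt-Bu, THF, 0 °C) should give 4-bromo-1-(methoxymethoxy)-2-[(1S)-1-{[5-(methoxymethoxy)-2-vinylphenyl]oxy}prop-2-en-1-yl]benzene F1. Ring-closing metathesis (second-generation Grubbs catalyst, CH2Cl2, 40 °C) should then give (2S)-2-[5-bromo-2-(methoxymethoxy)phenyl]-7-(methoxymethoxy)-2H-chromene F2. Dihydroxylation with OsO4 (cat.) and NMO in acetone/water should add both hydroxyls to the face opposite the C2 aryl group, and the route is rejoined at 9.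

Step 14. The exo transition state may not be preferred over the endo one, Lewis-basic sites of the diene may compete for boron and slow turnover, and facial control may erode with so large a diene. The fallback gives up catalyst control. It sets out from 14 and 19: the cycloaddition is run with silica-supported silver nanoparticles (CH2Cl2, 50 °C), which activate the 2′-hydroxychalcone without a chiral ligand. Because the (2R,3R)-flavanonol is already enantiopure, all cyclohexene isomers are diastereomers, and the all-trans (1R,2R,6S) isomer is separated by preparative HPLC. The route is rejoined at 20, and this fallback makes no new compound (F0).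

Step 2. An uncatalysed, chelation-assisted background addition at the ortho-alkoxy aldehyde may lower the enantiomeric purity, and divinylzinc free of magnesium salts may be difficult to prepare reproducibly. The fallback replaces asymmetric addition by resolution. It sets out from 2: vinylmagnesium bromide (THF, −78 °C) should give racemic 1-[5-bromo-2-(methoxymethoxy)phenyl]prop-2-en-1-ol F3. Lipase-catalysed kinetic resolution (immobilised Candida antarctica lipase B, vinyl acetate, MTBE, 30 °C) should acylate the R enantiomer to (1R)-1-[5-bromo-2-(methoxymethoxy)phenyl]prop-2-en-1-yl acetate F4, which is removed by chromatography. The unreacted S alcohol is 3, where the route is rejoined.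

Further compounds
F1 | step 6 | 4-bromo-1-(methoxymethoxy)-2-[(1S)-1-{[5-(methoxymethoxy)-2-vinylphenyl]oxy}prop-2-en-1-yl]benzene | C=C[C@H](Oc1cc(OCOC)ccc1C=C)c1cc(Br)ccc1OCOC
F2 | step 6 | (2S)-2-[5-bromo-2-(methoxymethoxy)phenyl]-7-(methoxymethoxy)-2H-chromene | C1=C[C@@H](c3cc(Br)ccc3OCOC)Oc2cc(OCOC)ccc12
F0 | step 14 | none | none
F3 | step 2 | racemic 1-[5-bromo-2-(methoxymethoxy)phenyl]prop-2-en-1-ol | C=CC(O)c1cc(Br)ccc1OCOC
F4 | step 2 | (1R)-1-[5-bromo-2-(methoxymethoxy)phenyl]prop-2-en-1-yl acetate | C=C[C@@H](OC(C)=O)c1cc(Br)ccc1OCOC
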